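## Structural features

Entonaemin A (28) is a 5,6,7,8-tetrahydro-1H-isochromen-8-one. Ring A (carbocycle C4a, C5, C6, C7, C8, C8a) and ring B (2H-pyran C1, O2, C3, C4, C4a, C8a) share the tetrasubstituted C4a=C8a double bond, and C3 carries an (E)-3-hydroxyprop-1-enyl chain (C9–C11). O2, C3=C4, C4a=C8a and the C8 carbonyl form one push–pull chromophore, a doubly vinylogous ester. The only stereocentres are adjacent: C6 (R, secondary, esterified by orsellinic acid) and C7 (R, tertiary carbinol with methyl), with the two oxygens syn and C7 lying between C6 and the C8 ketone. The fragile points are four. The C6 ester is vinylogously β to the C8 carbonyl through the C5 hydrogens and can be lost by E1cB elimination under base. The C7 hydroxyl beside it allows acyl shift and α-ketol chemistry. The dienyl ether of ring B is sensitive to acid and oxidants. The C11 alcohol is allylic. The ester joins a secondary alcohol next to a quaternary carbon to a 2,6-disubstituted benzoic acid, so it is hard to form once ring A exists. The real difficulty is to assemble the bicycle late and under nearly neutral conditions with ester and stereocentres already in place. The key step uses the fact that ring B is the closed valence isomer of the 1-oxatriene O=C3–C4=C4a–C8a=C1: joining C4a (vinyl iodide) to the α-carbon C8a of a C8 vinyl ketone closes ring A and, after β-hydride loss to the C1 methylene, sets up that oxatriene for closure of ring B.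

## Logic of the disconnections

28 from 27. The four O–Si bonds (O11, both phenol oxygens, O7) are cut. All hydroxyls are masked by groups that one fluoride reagent clears under weakly acidic conditions, because base would expel the C6 ester through the C5 hydrogens. The forward step must cleave aryl, primary and tertiary silyl ethers without harming the dienyl ether.

27 from 25 through 26. Ring B is opened at O2–C1 (retro-oxa-6π) to 26, and ring A at C4a–C8a (retro-Heck), which returns iodine to C4a and hydrogen to C8a. Two rings and the tetrasubstituted alkene disappear, and 25 is an acyclic chain that already holds C6, C7 and the ester. The forward step must insert 6-exo at the α-carbon of the vinyl ketone, and 25 must have iodine cis to the C3 carbonyl. In 25 the C7 oxygen is silylated and not free. A free tertiary hydroxyl there could add to C4a of the β-iodoenone (five-membered ring, addition–elimination), bind palladium, accept the neighbouring acyl group or start α-ketol chemistry. The silyl group leaves in the last step at no extra cost.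

25 from 24 and 23. The C8 carbonyl is traced to a carbinol and this to its PMB ether. A vinyl ketone cannot survive acetylide, iodide or acylation chemistry, so it is unveiled last. PMB withstands acid, base and organometallic steps and leaves under neutral oxidative conditions beside four silyl ethers. The forward deprotection and oxidation must touch neither the iodoenone nor the ester.

23 from 22. The C4a–I and C4–H bonds are cut (retro-hydroiodination). The stereodefined trisubstituted alkene becomes an alkyne with no geometry. The forward addition must be anti, so that iodine and the C3 carbonyl end cis, and must choose the ynone over the enone.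

22 from 21, and 21 from 16 and 20. The C3 ketone is taken back to the carbinol and the C3–C4 bond is cut between an acetylide and an aldehyde. This splits off the C9–C11 arm as 20 and makes the route convergent. The forward step must form the acetylide in the presence of the C6 ester: low temperature, one equivalent of a hindered base, no free hydroxyl beside the ester.

16 from 15, and 15 from 11 and 14. The O7–Si bond and the ester C–O bond at C6 are cut. The hindered benzoate is thus formed on an open-chain secondary alcohol, before any enone or ynone makes the C5 hydrogens acidic. The tertiary C7 hydroxyl needs no differentiation. The acylation needs the activated acid 14, which goes back through 13 to 12.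

11 from 10 and 9. The acetonide across O6 and O7 is restored and the PMB group on O8 removed. C8–OH is the one hydroxyl that must be told apart from C6–OH, so its protecting group must survive the acid that opens the acetonide.

9 from 7 through 8. The C8–C8a bond is cut (vinyl nucleophile plus aldehyde) and the alkyne is silylated again. The C8 epimers are of no consequence because C8 becomes a carbonyl.

7 from 6, and 6 from 4 through 5. The C8 aldehyde is traced to a terminal alkene, and the C5–C4a bond is cut between a primary triflate and an acetylide. C8 stays an alkene while C5 carries a leaving group, because a C8 hydroxyl or alkoxide would close a tetrahydrofuran onto C5 (the ring system of 3). The forward steps are an SN2 reaction at a β-oxygenated primary carbon and an ozonolysis that spares the alkyne.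

4 from 3, 2 and 1. The alkene is cut to the lactol carbonyl, the lactol to the lactone, the acetonide to the free diol. 1 supplies C5 to C8 with both stereocentres in the correct absolute sense (its CH2–O is C5, its carbonyl carbon C8), so no stereocentre is made or inverted anywhere.

20 from 18 and 17, by oxidation with Z to E isomerisation and by monosilylation of a symmetrical diol.

## Other disconnections considered

Alternative 1: The cut is the C8–C8a bond inside ring A.
- Forward step: keto ester A2 would come from 1 by acetonide formation, lactone opening, alkynylation at C5 and alkyne hydration. LiN(SiMe3)2 forms the kinetic enolate of its methyl ketone (C8a), which attacks the C8 ester in a 6-exo-trig Dieckmann closure to the 1,3-dione A1.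
- In its favour: the same chiral pool fixes C6 and C7. Ring A closes by a classical, catalyst-free reaction with no exo/endo question, and on this point it is better than the chosen plan.
- Against it: A1 holds only ring A. C1, the C3–C4 unit, the C9–C11 arm and ring B are still missing. The two carbonyls (C8, C4a) must be told apart, and C8a must be hydroxymethylated once although 1,3-diones tend to react twice. The acetonide must be removed with acid and replaced by the hindered ester on a ring alcohol, late.
- Mechanism: A1 and its enolates carry a β-oxygen at C6 and can eliminate and aromatise. The equilibrating C5 enolate of A2 has the same exit.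
- Step economy: the key step comes early and roughly eight to ten steps would follow it, against one in the chosen plan. No shorter total is expected.
- Balance: safer ring A closure, weaker convergence, harder end game.

Alternative 2: The cut is the C6–C7 bond.
- Forward step: the 1-acetylcyclopent-2-en-1-ol A4 is treated with Zn(OTf)2. Divalent zinc chelates the C8 hydroxyl and the acetyl oxygen, C6 shifts from C8 to the acetyl carbon (α-ketol rearrangement), and ketol A3 results with the C8 ketone conjugated to C8a=C4a.
- In its favour: one isomerisation creates the tertiary carbinol, the six-membered ring and the enone, driven by conjugation and relief of ring strain. The ester is already in place. Ring B would then be closed by desilylation and 6-endo-dig hydroalkoxylation of the C3≡C4 alkyne by the C1 hydroxyl, a well-precedented route to such pyrans. In the certainty of ring B closure it is the equal of or better than the chosen plan, and the ring A skeleton does not hinge on an exo/endo choice.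
- Against it: C8 of A4 offers two migrating groups, and the alkenyl carbon C8a is intrinsically the better migrator than C6, which bears an acyloxy group. The shift is reversible. C7 is created in the key step and depends on the chelate geometry and on the C8 configuration of A4, which must itself be made enantiopure together with C6. The ester can move to the tertiary hydroxyl under Lewis acid.
- Structure: the chosen plan takes both stereocentres from 1 and creates none.
- Step economy: A4 is a tetrasubstituted cyclopentene with four different arms and would need a long synthesis of its own, so no saving is expected.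

Alternative 3: The cuts are the ester C–O bond at C6 and the C1–C6 bond of the arene.
- Forward step: diol A6 is heated with diketo-dioxinone A7. Retro-[4+2] fragmentation gives acylketene A8, the C6 hydroxyl captures it as triketo ester A9, and NEt3 in the same flask folds A9 by aldol condensation and dehydration into the orsellinate of A5. One desilylation then gives 28.
- In its favour: it avoids the hindered acylation and all phenol protection (steps 9–11 and the aryl silyl ethers of the chosen route), so on protecting-group economy of the aryl part it is better. After its key step it needs one step, as does the chosen plan.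
- Against it: it does not make the bicyclic core A6, so it complements a core synthesis and does not replace one. A6 must be heated to about 100 °C and then exposed to an amine while C6 carries a β-keto ester, a good leaving group vinylogously β to the C8 carbonyl, which invites E1cB loss of the side chain. The tertiary C7 hydroxyl can compete for A8.
- Step economy: A7 needs two or three steps, about as many as 14, so the gain is small and is paid for with risk at the last stage.
- The idea could be moved to 11 of the chosen route, but the free phenols formed would need protection before step 15.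

Key step: step 20

## Remarks on the chemistry

- Positional numbers (C1–C11) are those of the isochromene skeleton of 28, also in open-chain compounds. TBS = tert-butyldimethylsilyl, TES = triethylsilyl, PMB = 4-methoxybenzyl.
- 28 is (6R,7R) with O6 and O7 syn. 1 is (3R,4R) and maps onto C8–C5 without inversion. C6 and C7 keep the spatial arrangement of 1 throughout. Because CIP descriptors change with the substituents, the SMILES strings define the configuration of intermediates.
- C8 in 8–11, 15, 16 and 21–24 and C3 in 21 are epimeric mixtures. Both centres become carbonyl carbons (steps 16 and 19).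

## Route

Step 1
Reactants: 1 2-C-methyl-D-erythrono-1,4-lactone
Product: 2 2,3-O-isopropylidene-2-C-methyl-D-erythrono-1,4-lactone
Conditions: Me2C(OMe)2, TsOH·H2O (cat.), acetone, rt
Reagents that add atoms: 2,2-dimethoxypropane COC(C)(C)OC
Why: Acid-catalysed transketalisation of the cis-diol gives the cis-fused dioxolane; no stereocentre is touched and both hydroxyls are masked for the hydride, ylide and organometallic steps.

Step 2
Reactants: 2 2,3-O-isopropylidene-2-C-methyl-D-erythrono-1,4-lactone
Product: 3 2,3-O-isopropylidene-2-C-methyl-D-erythrofuranose (lactol; both anomers)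
Conditions: i-Bu2AlH (1.1 equiv), CH2Cl2, −78 °C; aq. KNaC4H4O6
Reagents that add atoms: none
Why: Partial hydride reduction of a γ-lactone stops at the tetrahedral aluminium lactolate at low temperature; the anomeric centre is of no consequence.

Step 3
Reactants: 3 2,3-O-isopropylidene-2-C-methyl-D-erythrofuranose
Product: 4 (5-ethenyl-2,2,5-trimethyl-1,3-dioxolan-4-yl)methanol (C6,C7-acetonide; C5–OH; C8 as alkene carbon)
Conditions: Ph3PCH3Br (3 equiv), KOt-Bu (2.9 equiv), THF, 0 → 50 °C
Reagents that add atoms: methyltriphenylphosphonium bromide C[P+](c1ccccc1)(c1ccccc1)c1ccccc1.[Br-]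
Why: Wittig methylenation of the open hydroxy-aldehyde form of the lactol; C7 is quaternary and cannot epimerise, and the alkene is a non-nucleophilic mask of the C8 aldehyde while C5 is activated.

Step 4
Reactants: 4 (5-ethenyl-2,2,5-trimethyl-1,3-dioxolan-4-yl)methanol
Product: 6 trimethyl[3-(5-ethenyl-2,2,5-trimethyl-1,3-dioxolan-4-yl)prop-1-ynyl]silane, via primary triflate 5 (not isolated)
Conditions: Tf2O, 2,6-lutidine, CH2Cl2, −78 °C; then Me3SiC≡CLi (from Me3SiC≡CH, n-BuLi), THF/DMPU, −78 → −20 °C
Reagents that add atoms: ethynyltrimethylsilane C#C[Si](C)(C)C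
Why: Triflate formation and SN2 displacement by the lithium acetylide form the C5–C4a bond; with C8 still an alkene no oxygen nucleophile can close a tetrahydrofuran onto C5, and C6 is not involved, so its configuration is retained.

Step 5
Reactants: 6 trimethyl[3-(5-ethenyl-2,2,5-trimethyl-1,3-dioxolan-4-yl)prop-1-ynyl]silane
Product: 7 2,2,4-trimethyl-5-[3-(trimethylsilyl)prop-2-ynyl]-1,3-dioxolane-4-carbaldehyde
Conditions: O3, CH2Cl2, −78 °C (to consumption of the alkene); then Me2S, −78 °C → rt
Reagents that add atoms: ozone [O-][O+]=O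
Why: Ozonolysis with reductive work-up cleaves the terminal alkene far faster than the silylated alkyne; the aldehyde has no α-hydrogen and is configurationally stable.

Step 6
Reactants: 7 2,2,4-trimethyl-5-[3-(trimethylsilyl)prop-2-ynyl]-1,3-dioxolane-4-carbaldehyde
Product: 9 1-[2,2,4-trimethyl-5-(prop-2-ynyl)-1,3-dioxolan-4-yl]prop-2-en-1-ol, via silylated alkynyl carbinol 8 (not isolated)
Conditions: CH2=CHMgBr (1.5 equiv), THF, −78 → 0 °C; then MeOH, K2CO3, rt
Reagents that add atoms: vinylmagnesium bromide C=C[Mg]Br
Why: Grignard 1,2-addition builds the C8–C8a bond (the C8 epimers converge in step 19), and methanolysis of the C(sp)–Si bond in the same flask frees the terminal alkyne before any base-labile aryl silyl ether is present.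

Step 7
Reactants: 9 1-[2,2,4-trimethyl-5-(prop-2-ynyl)-1,3-dioxolan-4-yl]prop-2-en-1-ol
Product: 10 4-{1-[(4-methoxybenzyl)oxy]prop-2-enyl}-2,2,4-trimethyl-5-(prop-2-ynyl)-1,3-dioxolane
Conditions: NaH (1.3 equiv), 4-MeOC6H4CH2Cl, Bu4NI (cat.), DMF, 0 °C → rt
Reagents that add atoms: 4-methoxybenzyl chloride COc1ccc(CCl)cc1
Why: Williamson etherification of the only hydroxyl; the PMB ether survives the acid of step 8 and every later step and is removable oxidatively beside silyl ethers and the ester.

Step 8
Reactants: 10 4-{1-[(4-methoxybenzyl)oxy]prop-2-enyl}-2,2,4-trimethyl-5-(prop-2-ynyl)-1,3-dioxolane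
Product: 11 3-[(4-methoxybenzyl)oxy]-4-methyloct-1-en-7-yne-4,5-diol
Conditions: AcOH/H2O (4:1), 45 °C
Reagents that add atoms: none
Why: Acid hydrolysis of the acetonide releases the secondary C6 and tertiary C7 hydroxyls; the PMB ether, alkene and alkyne are inert to dilute acetic acid.

Step 9
Reactants: 12 orsellinic acid
Product: 13 tert-butyldimethylsilyl 2,4-bis(tert-butyldimethylsilyloxy)-6-methylbenzoate
Conditions: TBSCl (3.5 equiv), imidazole, DMF, rt
Reagents that add atoms: tert-butyldimethylsilyl chloride CC(C)(C)[Si](C)(C)Cl
Why: Exhaustive silylation gives the two aryl silyl ethers and the silyl ester in one operation.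

Step 10
Reactants: 13 tert-butyldimethylsilyl 2,4-bis(tert-butyldimethylsilyloxy)-6-methylbenzoate
Product: 14 2,4-bis(tert-butyldimethylsilyloxy)-6-methylbenzoyl chloride
Conditions: (COCl)2 (1.2 equiv), DMF (cat.), CH2Cl2, 0 °C → rt; evaporate and use crude
Reagents that add atoms: oxalyl chloride ClC(=O)C(Cl)=O
Why: Silyl esters are converted directly into acid chlorides by oxalyl chloride under DMF catalysis (Vilsmeier-type activation) without free acid or HCl, so the aryl silyl ethers survive.

Step 11
Reactants: 11 3-[(4-methoxybenzyl)oxy]-4-methyloct-1-en-7-yne-4,5-diol; 14 2,4-bis(tert-butyldimethylsilyloxy)-6-methylbenzoyl chloride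
Product: 15 4-hydroxy-3-[(4-methoxybenzyl)oxy]-4-methyloct-1-en-7-yn-5-yl 2,4-bis(tert-butyldimethylsilyloxy)-6-methylbenzoate
Conditions: 14 (1.5 equiv), Et3N, DMAP (0.3 equiv), CH2Cl2, 0 °C → rt
Reagents that add atoms: none
Why: DMAP-catalysed acylation; the secondary C6 hydroxyl reacts while the tertiary C7 hydroxyl is too hindered, the C6–O bond is not broken so configuration is retained, and the congested ester is made on a flexible chain before any base-sensitive enone exists.

Step 12
Reactants: 15 4-hydroxy-3-[(4-methoxybenzyl)oxy]-4-methyloct-1-en-7-yn-5-yl 2,4-bis(tert-butyldimethylsilyloxy)-6-methylbenzoate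
Product: 16 3-[(4-methoxybenzyl)oxy]-4-methyl-4-(triethylsilyloxy)oct-1-en-7-yn-5-yl 2,4-bis(tert-butyldimethylsilyloxy)-6-methylbenzoate
Conditions: Et3SiOTf (1.5 equiv), 2,6-lutidine, CH2Cl2, −78 → 0 °C
Reagents that add atoms: triethylsilyl trifluoromethanesulfonate CC[Si](CC)(CC)OS(=O)(=O)C(F)(F)F
Why: Silyl triflate silylation of the tertiary alcohol; the cap prevents alkoxide formation next to the ester in step 15 and conjugate attack of O7 on C4a of the iodoenone later.

Step 13
Reactants: 17 (Z)-but-2-ene-1,4-diol
Product: 18 (Z)-4-(tert-butyldimethylsilyloxy)but-2-en-1-ol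
Conditions: NaH (1.0 equiv), THF, 0 °C; then TBSCl (1.0 equiv)
Reagents that add atoms: tert-butyldimethylsilyl chloride CC(C)(C)[Si](C)(C)Cl
Why: Monosilylation of the symmetrical diol through its sparingly soluble monosodium alkoxide.

Step 14
Reactants: 18 (Z)-4-(tert-butyldimethylsilyloxy)but-2-en-1-ol
Product: 20 (E)-4-(tert-butyldimethylsilyloxy)but-2-enal, via Z-enal 19 (not isolated)
Conditions: pyridinium chlorochromate (C5H5NH)[CrO3Cl] (1.5 equiv), CH2Cl2, rt
Reagents that add atoms: none
Why: Chromate oxidation of the allylic alcohol; under the mildly acidic conditions the Z-enal equilibrates to the conjugated E-enal, the thermodynamic isomer.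

Step 15
Reactants: 16 3-[(4-methoxybenzyl)oxy]-4-methyl-4-(triethylsilyloxy)oct-1-en-7-yn-5-yl 2,4-bis(tert-butyldimethylsilyloxy)-6-methylbenzoate; 20 (E)-4-(tert-butyldimethylsilyloxy)but-2-enal
Product: 21 (E)-12-(tert-butyldimethylsilyloxy)-9-hydroxy-3-[(4-methoxybenzyl)oxy]-4-methyl-4-(triethylsilyloxy)dodeca-1,10-dien-7-yn-5-yl 2,4-bis(tert-butyldimethylsilyloxy)-6-methylbenzoate
Conditions: LiN(SiMe3)2 (1.05 equiv), THF, −78 °C; then 20 (1.3 equiv), −78 °C; aq. NH4Cl
Reagents that add atoms: none
Why: Deprotonation of the terminal alkyne and 1,2-addition of the lithium acetylide to the enal form the C3–C4 bond; at −78 °C the doubly ortho-substituted benzoate is not attacked, and the new C3 carbinol (both epimers) is oxidised next.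

Step 16
Reactants: 21 (E)-12-(tert-butyldimethylsilyloxy)-9-hydroxy-3-[(4-methoxybenzyl)oxy]-4-methyl-4-(triethylsilyloxy)dodeca-1,10-dien-7-yn-5-yl 2,4-bis(tert-butyldimethylsilyloxy)-6-methylbenzoate
Product: 22 (E)-12-(tert-butyldimethylsilyloxy)-3-[(4-methoxybenzyl)oxy]-4-methyl-9-oxo-4-(triethylsilyloxy)dodeca-1,10-dien-7-yn-5-yl 2,4-bis(tert-butyldimethylsilyloxy)-6-methylbenzoate
Conditions: MnO2 (activated, 20 equiv), CH2Cl2, rt
Reagents that add atoms: none
Why: MnO2 oxidation of a doubly activated (allylic and propargylic) alcohol under neutral conditions, which avoids base-induced loss of the C6 ester from the ynone.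

Step 17
Reactants: 22 (E)-12-(tert-butyldimethylsilyloxy)-3-[(4-methoxybenzyl)oxy]-4-methyl-9-oxo-4-(triethylsilyloxy)dodeca-1,10-dien-7-yn-5-yl 2,4-bis(tert-butyldimethylsilyloxy)-6-methylbenzoate
Product: 23 (7Z,10E)-12-(tert-butyldimethylsilyloxy)-7-iodo-3-[(4-methoxybenzyl)oxy]-4-methyl-9-oxo-4-(triethylsilyloxy)dodeca-1,7,10-trien-5-yl 2,4-bis(tert-butyldimethylsilyloxy)-6-methylbenzoate
Conditions: NaI (2 equiv), AcOH (5 equiv), MeCN, 0 °C → rt, dark
Reagents that add atoms: sodium iodide [Na+].[I-]
Why: Conjugate addition of iodide to the ynone at C4a and protonation of the allenolate at C4 anti to iodine (anti hydroiodination) give the Z-β-iodoenone with iodine cis to the C3 carbonyl; the ynone is far more electrophilic than the enone, and dilute acid leaves the silyl ethers intact.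

Step 18
Reactants: 23 (7Z,10E)-12-(tert-butyldimethylsilyloxy)-7-iodo-3-[(4-methoxybenzyl)oxy]-4-methyl-9-oxo-4-(triethylsilyloxy)dodeca-1,7,10-trien-5-yl 2,4-bis(tert-butyldimethylsilyloxy)-6-methylbenzoate
Product: 24 (7Z,10E)-12-(tert-butyldimethylsilyloxy)-3-hydroxy-7-iodo-4-methyl-9-oxo-4-(triethylsilyloxy)dodeca-1,7,10-trien-5-yl 2,4-bis(tert-butyldimethylsilyloxy)-6-methylbenzoate
Conditions: DDQ (1.5 equiv), CH2Cl2/pH 7 phosphate buffer (10:1), 0 °C → rt
Reagents that add atoms: none
Why: Oxidative cleavage of the PMB ether (hydride abstraction by DDQ, hydrolysis of the oxocarbenium ion); the silylated C7 oxygen cannot trap the cation as an acetal.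

Step 19
Reactants: 24 (7Z,10E)-12-(tert-butyldimethylsilyloxy)-3-hydroxy-7-iodo-4-methyl-9-oxo-4-(triethylsilyloxy)dodeca-1,7,10-trien-5-yl 2,4-bis(tert-butyldimethylsilyloxy)-6-methylbenzoate
Product: 25 (7Z,10E)-12-(tert-butyldimethylsilyloxy)-7-iodo-4-methyl-3,9-dioxo-4-(triethylsilyloxy)dodeca-1,7,10-trien-5-yl 2,4-bis(tert-butyldimethylsilyloxy)-6-methylbenzoate (open-chain Z-iodoenone vinyl ketone)
Conditions: Dess–Martin periodinane (1.5 equiv), CH2Cl2, 0 °C → rt; used at once
Reagents that add atoms: none
Why: Dess–Martin oxidation of the secondary allylic alcohol to the vinyl ketone; with O7 silylated there is no glycol to cleave, and the sensitive enone is made last.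

Step 20
Reactants: 25 (7Z,10E)-12-(tert-butyldimethylsilyloxy)-7-iodo-4-methyl-3,9-dioxo-4-(triethylsilyloxy)dodeca-1,7,10-trien-5-yl 2,4-bis(tert-butyldimethylsilyloxy)-6-methylbenzoate
Product: 27 7-O-triethylsilyl-tris-O-(tert-butyldimethylsilyl)entonaemin A, via 1-oxatriene 26 (not isolated)
Conditions: Pd(OAc)2 (10 mol %), PPh3 (25 mol %), Ag2CO3 (2 equiv), MeCN, 60 °C, degassed, dark
Reagents that add atoms: none
Why: Proposed new method: zerovalent palladium formed in situ from Pd(OAc)2 and PPh3 inserts into the C4a–I bond with retention of the Z geometry, Ag2CO3 strips iodide to give a cationic divalent vinylpalladium species, and this adds syn across the tethered vinyl ketone so that C4a bonds to C8a and palladium ends on C1; the closest known reaction types are the intramolecular 6-exo Heck cyclisation of vinyl iodides and cross-coupling/oxa-6π cascades to fused 2H-pyrans, here merged on one acyclic chain. Ring A closes in the 6-exo-trig mode. Rotation about C8a–C1 and syn β-hydride elimination of the only β-hydrogen (on C8a) release the 2-methylidene-3-alkylidene ketone 26 and return zerovalent palladium, the carbonate taking up HI. In 26 the C3 carbonyl, C4=C4a and C8a=C1 form a 1-oxatriene held s-cis by ring A and by the Z alkene, and ring B closes by thermal disrotatory oxa-6π electrocyclisation (O2–C1 bond). No stereocentre is created; C6 and C7 are spectators, C7 being quaternary and the base weak and insoluble. The selectivity needed is 6-exo insertion at the α-carbon over 7-endo insertion at the electronically preferred terminal carbon; it rests on the four-atom tether, the strong exo preference of small-ring carbopalladation and the fully substituted C7, which folds the chain. The second requirement, the C3 carbonyl cis to C8a, is built in by the anti hydroiodination of step 17. The closed pyran should be favoured because the bis-exocyclic dienone becomes a vinylogous ester (O2–C3=C4–C4a=C8a–C8=O).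

Step 21
Reactants: 27 7-O-triethylsilyl-tris-O-(tert-butyldimethylsilyl)entonaemin A
Product: 28 entonaemin A
Conditions: HF·pyridine, pyridine, THF, 0 °C → rt
Reagents that add atoms: none
Why: Fluoride-mediated cleavage of all four silyl ethers under buffered, weakly acidic conditions, which avoids base-induced E1cB loss of the C6 ester and acyl migration.

## Compound list

1 | 2-C-methyl-D-erythrono-1,4-lactone, (3R,4R) | O[C@@H]1COC(=O)[C@]1(C)O | starting material
2 | 2,3-O-isopropylidene-2-C-methyl-D-erythrono-1,4-lactone | CC1(C)O[C@@H]2COC(=O)[C@]2(C)O1 | intermediate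
3 | 2,3-O-isopropylidene-2-C-methyl-D-erythrofuranose (anomers) | CC1(C)O[C@@H]2COC(O)[C@]2(C)O1 | intermediate
4 | (5-ethenyl-2,2,5-trimethyl-1,3-dioxolan-4-yl)methanol | C=C[C@]1(C)OC(C)(C)O[C@@H]1CO | intermediate
5 | primary triflate of 4 | C=C[C@]1(C)OC(C)(C)O[C@@H]1COS(=O)(=O)C(F)(F)F | intermediate (not isolated)
6 | trimethyl[3-(5-ethenyl-2,2,5-trimethyl-1,3-dioxolan-4-yl)prop-1-ynyl]silane | C=C[C@]1(C)OC(C)(C)O[C@@H]1CC#C[Si](C)(C)C | intermediate
7 | 2,2,4-trimethyl-5-[3-(trimethylsilyl)prop-2-ynyl]-1,3-dioxolane-4-carbaldehyde | O=C[C@]1(C)OC(C)(C)O[C@@H]1CC#C[Si](C)(C)C | intermediate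
8 | 1-{2,2,4-trimethyl-5-[3-(trimethylsilyl)prop-2-ynyl]-1,3-dioxolan-4-yl}prop-2-en-1-ol (C8 epimers) | C=CC(O)[C@]1(C)OC(C)(C)O[C@@H]1CC#C[Si](C)(C)C | intermediate (not isolated)
9 | 1-[2,2,4-trimethyl-5-(prop-2-ynyl)-1,3-dioxolan-4-yl]prop-2-en-1-ol (C8 epimers) | C=CC(O)[C@]1(C)OC(C)(C)O[C@@H]1CC#C | intermediate
10 | PMB ether of 9 | C=CC(OCc1ccc(OC)cc1)[C@]2(C)OC(C)(C)O[C@@H]2CC#C | intermediate
11 | 3-[(4-methoxybenzyl)oxy]-4-methyloct-1-en-7-yne-4,5-diol | C=CC(OCc1ccc(OC)cc1)[C@](C)(O)[C@H](O)CC#C | intermediate
12 | orsellinic acid | Cc1cc(O)cc(O)c1C(O)=O | starting material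
13 | TBS 2,4-bis(TBS-oxy)-6-methylbenzoate | Cc1cc(O[Si](C)(C)C(C)(C)C)cc(O[Si](C)(C)C(C)(C)C)c1C(=O)O[Si](C)(C)C(C)(C)C | intermediate
14 | 2,4-bis(TBS-oxy)-6-methylbenzoyl chloride | Cc1cc(O[Si](C)(C)C(C)(C)C)cc(O[Si](C)(C)C(C)(C)C)c1C(Cl)=O | intermediate
15 | C6 orsellinate of 11 (C7–OH free) | C=CC(OCc1ccc(OC)cc1)[C@](C)(O)[C@H](OC(=O)c1c(C)cc(O[Si](C)(C)C(C)(C)C)cc1O[Si](C)(C)C(C)(C)C)CC#C | intermediate
16 | C7 TES ether of 15 | C=CC(OCc1ccc(OC)cc1)[C@](C)(O[Si](CC)(CC)CC)[C@H](OC(=O)c1c(C)cc(O[Si](C)(C)C(C)(C)C)cc1O[Si](C)(C)C(C)(C)C)CC#C | intermediate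
17 | (Z)-but-2-ene-1,4-diol | OC/C=C\CO | starting material
18 | (Z)-4-(TBS-oxy)but-2-en-1-ol | OC/C=C\CO[Si](C)(C)C(C)(C)C | intermediate
19 | (Z)-4-(TBS-oxy)but-2-enal | O=C/C=C\CO[Si](C)(C)C(C)(C)C | intermediate (not isolated)
20 | (E)-4-(TBS-oxy)but-2-enal | O=C/C=C/CO[Si](C)(C)C(C)(C)C | intermediate
21 | C3 carbinol (enynol; C3 and C8 epimers) | C=CC(OCc1ccc(OC)cc1)[C@](C)(O[Si](CC)(CC)CC)[C@H](OC(=O)c1c(C)cc(O[Si](C)(C)C(C)(C)C)cc1O[Si](C)(C)C(C)(C)C)CC#CC(O)/C=C/CO[Si](C)(C)C(C)(C)C | intermediate
22 | dienynone | C=CC(OCc1ccc(OC)cc1)[C@](C)(O[Si](CC)(CC)CC)[C@H](OC(=O)c1c(C)cc(O[Si](C)(C)C(C)(C)C)cc1O[Si](C)(C)C(C)(C)C)CC#CC(=O)/C=C/CO[Si](C)(C)C(C)(C)C | intermediate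
23 | Z-iodoenone, C8 PMB ether | C=CC(OCc1ccc(OC)cc1)[C@](C)(O[Si](CC)(CC)CC)[C@H](OC(=O)c1c(C)cc(O[Si](C)(C)C(C)(C)C)cc1O[Si](C)(C)C(C)(C)C)C/C(I)=C/C(=O)/C=C/CO[Si](C)(C)C(C)(C)C | intermediate
24 | Z-iodoenone, C8 carbinol | C=CC(O)[C@](C)(O[Si](CC)(CC)CC)[C@H](OC(=O)c1c(C)cc(O[Si](C)(C)C(C)(C)C)cc1O[Si](C)(C)C(C)(C)C)C/C(I)=C/C(=O)/C=C/CO[Si](C)(C)C(C)(C)C | intermediate
25 | open-chain Z-iodoenone vinyl ketone (key-step precursor, O7 silylated) | C=CC(=O)[C@](C)(O[Si](CC)(CC)CC)[C@H](OC(=O)c1c(C)cc(O[Si](C)(C)C(C)(C)C)cc1O[Si](C)(C)C(C)(C)C)C/C(I)=C/C(=O)/C=C/CO[Si](C)(C)C(C)(C)C | intermediate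
26 | 1-oxatriene (2-methylidene-3-alkylidene cyclohexanone, C3 carbonyl cis to C8a) | C=C1C(=O)[C@](C)(O[Si](CC)(CC)CC)[C@H](OC(=O)c2c(C)cc(O[Si](C)(C)C(C)(C)C)cc2O[Si](C)(C)C(C)(C)C)C/C1=C/C(=O)/C=C/CO[Si](C)(C)C(C)(C)C | intermediate (not isolated)
27 | 7-O-triethylsilyl-tris-O-(tert-butyldimethylsilyl)entonaemin A | Cc1cc(O[Si](C)(C)C(C)(C)C)cc(O[Si](C)(C)C(C)(C)C)c1C(=O)O[C@@H]1CC2=C(COC(/C=C/CO[Si](C)(C)C(C)(C)C)=C2)C(=O)[C@]1(C)O[Si](CC)(CC)CC | intermediate
28 | entonaemin A, (6R,7R) | Cc1cc(O)cc(O)c1C(=O)O[C@@H]1CC2=C(COC(/C=C/CO)=C2)C(=O)[C@]1(C)O | target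

## Step count and least certain steps

Total: 21 steps. Longest linear sequence: 17 steps (1–8, 11, 12, 15–21). The side branches are steps 9–10 (acid chloride 14) and 13–14 (enal 20).

Step 20 (key step, the one step beyond established reaction types).
- What may go wrong: insertion at the terminal carbon of the vinyl ketone (7-endo), which electronics favour; Z/E isomerisation of the β-acyl vinylpalladium species before insertion, which would leave a dienone that cannot close; phosphine-triggered oligomerisation of the vinyl ketone.
- Fallback with known chemistry, from 24: the same palladium conditions are applied one step earlier, to the C8 carbinol. The acceptor is then an electronically unbiased terminal alkene, for which 6-exo Heck closure of vinyl iodides to exocyclic 1,3-dienes is the established mode. β-Hydride loss and oxa-6π closure would give the 8-hydroxy 2H-pyran F1. Oxidation of its allylic C8 hydroxyl (MnO2 or Dess–Martin periodinane) comes back to the route at 27.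

Step 15.
- What may go wrong: base-induced β-elimination of the C6 carboxylate across C5–C6, or attack on the ester, if acetylide formation is slow or the temperature rises.
- Fallback, from 16: iodination of the terminal alkyne (N-iodosuccinimide, AgNO3 cat., acetone) gives the 1-iodoalkyne F2. Nozaki–Hiyama–Kishi coupling with 20 (CrCl2, divalent chromium, with NiCl2 cat., THF, rt) forms the same C3–C4 bond without any base and comes back at 21.

Step 11.
- What may go wrong: slow acylation, because the acid chloride is doubly ortho-substituted and the alcohol lies next to a quaternary carbon; loss of the ortho silyl ether on long reaction times.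
- Fallback, from 12 and 11: 12 is converted with acetone, (CF3CO)2O and CF3CO2H into the benzodioxinone F3 and silylated to F4. The sodium alkoxide of 11 (NaN(SiMe3)2, THF, 0 °C) opens F4 at the carbonyl (transesterification of a salicylate acetonide) to the ester F5 with a free ortho phenol. TBSCl and imidazole then silylate the phenol(s) only and come back at 15.

Step 3.
- What may go wrong: incomplete olefination, because the lactol opens reluctantly to a hindered aldehyde with a quaternary α-carbon.
- Fallback, from 3: CH2=CHMgBr gives the diol F6. Its primary hydroxyl is silylated (TBSCl, imidazole) to F7, the C8 hydroxyl is protected (NaH, 4-MeOC6H4CH2Cl) to give F8, and Bu4NF frees the primary alcohol F9. Only now is C5 activated as the triflate F10 (Tf2O, 2,6-lutidine), so no tetrahydrofuran can form. Displacement with Me3SiC≡CLi gives F11, and K2CO3 in MeOH comes back at 10.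

Step 21.
- What may go wrong: incomplete cleavage of the aryl and tertiary silyl ethers, or decomposition of the dienyl ether on long exposure to HF.
- Fallback, from 27: staged deprotection. KHF2 in MeOH at rt removes the two aryl silyl ethers selectively to give the diphenol F12. A short treatment with HF·pyridine (or aqueous HF in MeCN) then removes the two alkyl silyl ethers and comes back at 28.

## Further compounds

F1 | step 20 | 8-hydroxy analogue of 27 (2H-pyran, C8 carbinol) | Cc1cc(O[Si](C)(C)C(C)(C)C)cc(O[Si](C)(C)C(C)(C)C)c1C(=O)O[C@@H]1CC2=C(COC(/C=C/CO[Si](C)(C)C(C)(C)C)=C2)C(O)[C@]1(C)O[Si](CC)(CC)CC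
F2 | step 15 | 1-iodoalkyne derived from 16 | C=CC(OCc1ccc(OC)cc1)[C@](C)(O[Si](CC)(CC)CC)[C@H](OC(=O)c1c(C)cc(O[Si](C)(C)C(C)(C)C)cc1O[Si](C)(C)C(C)(C)C)CC#CI
F3 | step 11 | 7-hydroxy-2,2,5-trimethyl-4H-1,3-benzodioxin-4-one | Cc1cc(O)cc2OC(C)(C)OC(=O)c12
F4 | step 11 | 7-(tert-butyldimethylsilyloxy)-2,2,5-trimethyl-4H-1,3-benzodioxin-4-one | Cc1cc(O[Si](C)(C)C(C)(C)C)cc2OC(C)(C)OC(=O)c12
F5 | step 11 | C6 ester of 11 with 4-(TBS-oxy)-2-hydroxy-6-methylbenzoic acid | C=CC(OCc1ccc(OC)cc1)[C@](C)(O)[C@H](OC(=O)c1c(C)cc(O[Si](C)(C)C(C)(C)C)cc1O)CC#C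
F6 | step 3 | 1-[5-(hydroxymethyl)-2,2,4-trimethyl-1,3-dioxolan-4-yl]prop-2-en-1-ol | C=CC(O)[C@]1(C)OC(C)(C)O[C@@H]1CO
F7 | step 3 | primary TBS ether of F6 | C=CC(O)[C@]1(C)OC(C)(C)O[C@@H]1CO[Si](C)(C)C(C)(C)C
F8 | step 3 | C8 PMB ether of F7 | C=CC(OCc1ccc(OC)cc1)[C@]2(C)OC(C)(C)O[C@@H]2CO[Si](C)(C)C(C)(C)C
F9 | step 3 | C5 alcohol with C8 PMB ether | C=CC(OCc1ccc(OC)cc1)[C@]2(C)OC(C)(C)O[C@@H]2CO
F10 | step 3 | primary triflate of F9 | C=CC(OCc1ccc(OC)cc1)[C@]2(C)OC(C)(C)O[C@@H]2COS(=O)(=O)C(F)(F)F
F11 | step 3 | C-trimethylsilyl derivative of 10 | C=CC(OCc1ccc(OC)cc1)[C@]2(C)OC(C)(C)O[C@@H]2CC#C[Si](C)(C)C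
F12 | step 21 | 11-O-TBS-7-O-TES-entonaemin A (free phenols) | Cc1cc(O)cc(O)c1C(=O)O[C@@H]1CC2=C(COC(/C=C/CO[Si](C)(C)C(C)(C)C)=C2)C(=O)[C@]1(C)O[Si](CC)(CC)CC
A1 | alternative 1 | ring A 1,3-dione with C6,C7 acetonide | O=C1CC(=O)[C@]2(C)OC(C)(C)O[C@@H]2C1
A2 | alternative 1 | methyl 2,2,4-trimethyl-5-(2-oxopropyl)-1,3-dioxolane-4-carboxylate | COC(=O)[C@]1(C)OC(C)(C)O[C@@H]1CC(C)=O
A3 | alternative 2 | ring A ketol with enyne and silyloxymethyl arms | Cc1cc(O[Si](C)(C)C(C)(C)C)cc(O[Si](C)(C)C(C)(C)C)c1C(=O)O[C@@H]1CC(C#C/C=C/CO[Si](C)(C)C(C)(C)C)=C(CO[Si](C)(C)C(C)(C)C)C(=O)[C@]1(C)O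
A4 | alternative 2 | 1-acetylcyclopent-2-en-1-ol precursor (C6 ester, C8 carbinol) | CC(=O)[C@]1(O)C(CO[Si](C)(C)C(C)(C)C)=C(C#C/C=C/CO[Si](C)(C)C(C)(C)C)C[C@H]1OC(=O)c1c(C)cc(O[Si](C)(C)C(C)(C)C)cc1O[Si](C)(C)C(C)(C)C
A5 | alternative 3 | 11-O-(tert-butyldimethylsilyl)entonaemin A | Cc1cc(O)cc(O)c1C(=O)O[C@@H]1CC2=C(COC(/C=C/CO[Si](C)(C)C(C)(C)C)=C2)C(=O)[C@]1(C)O
A6 | alternative 3 | 11-O-TBS core diol (C6 and C7 hydroxyls free) | O[C@@H]1CC2=C(COC(/C=C/CO[Si](C)(C)C(C)(C)C)=C2)C(=O)[C@]1(C)O
A7 | alternative 3 | 6-(2,4-dioxopentyl)-2,2-dimethyl-4H-1,3-dioxin-4-one | CC(=O)CC(=O)CC1=CC(=O)OC(C)(C)O1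
A8 | alternative 3 | 3,5,7-trioxoocta-1-en-1-one (acylketene) | CC(=O)CC(=O)CC(=O)C=C=O
A9 | alternative 3 | C6 3,5,7-trioxooctanoate of A6 | CC(=O)CC(=O)CC(=O)CC(=O)O[C@@H]1CC2=C(COC(/C=C/CO[Si](C)(C)C(C)(C)C)=C2)C(=O)[C@]1(C)O
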